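**Retrosynthetic overview**

1. Labels: C-a = C(OH)(CO2Me); C-b = CH on chromone C-2; C-c = CH between C-a and C-d; C-d = O–CH bridgehead; C-e = O–C bridgehead; ring F = benzo ring of the oxygen bridge. The strategy rests on the 2,6-dihydroxyphenyl ring standing on the fully substituted bridgehead C-e, with C-1′ between the two oxygen-bearing carbons C-2′ and C-6′.
2. Last disconnection: that resorcinol ring ⇒ vinylketene (from cyclobutenone) + the bridgehead ynol silyl ether C-e–C≡C–OSi(i-Pr)3 of the complete skeleton (benzannulation; bonds C-1′–C-2′, C-5′–C-6′, C-2′–C-3′).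
3. Skeleton ⇒ exo Diels–Alder reaction of a 1-(silyloxyethynyl)isobenzofuran (ring F, C-d, O, C-e) with the C-b=C-c bond of an enantiopure cyclopenta[b]chromone that already carries C-a, so that C-a directs the four new centres.
4. Isobenzofuran ⇒ tetrazine-induced release from an aryne–furan adduct after acetylide oxidation and O-silylation. Dienophile ⇒ chromone from 3,5-dihydroxybenzyl alcohol (enaminone acylation), vinyl addition, C-2 vinylation, ring-closing metathesis, chiral chromatography.
5. Ring order: oxanorbornadiene (aryne Diels–Alder) → pyranone → cyclopentene → oxygen-bridged bicycle rebuilt on the cyclopentene → resorcinol ring last.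

Key step: step 21

Remark: the target is read from its SMILES as the cis-exo adduct with the C-a hydroxyl syn to the oxygen bridge (C-a S, C-b R, C-c R, C-d R, C-e S). A carbonyl insertion of an exo C-c–metal bond would be expected to place that hydroxyl anti to the bridge, so the bicycle is instead built by cycloaddition onto a dienophile whose C-a is already set.
Remark: the absolute configuration of the resolved dienophile is to be assigned after separation (X-ray or VCD); the base-labile side-chain acetate is introduced only after the last strongly basic operation.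

**Route**

Step 1
Reactants: 1 4-hydroxy-3-methylbenzaldehyde
Product: 2 3-methyl-4-[(triisopropylsilyl)oxy]benzaldehyde
Conditions: i-Pr3SiCl, imidazole, DMF, 23 °C
Reagents that add atoms: chlorotriisopropylsilane, CC(C)[Si](Cl)(C(C)C)C(C)C
Why: Imidazole-promoted silylation of the phenol gives a bulky silyl ether that survives the peracid and lithium amide steps and supplies the steric bias used in step 6.

Step 2
Reactants: 2 3-methyl-4-[(triisopropylsilyl)oxy]benzaldehyde
Product: 4 3-methyl-4-[(triisopropylsilyl)oxy]phenol, via aryl formate 3 (not isolated)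
Conditions: mCPBA, CH2Cl2, 0 → 23 °C; then Et3N, MeOH, 23 °C
Reagents that add atoms: 3-chloroperbenzoic acid, OOC(=O)c1cccc(Cl)c1
Why: Baeyer–Villiger oxidation with migration of the electron-rich aryl group gives the formate, and mild methanolysis frees the phenol without touching the aryl silyl ether.

Step 3
Reactants: 4 3-methyl-4-[(triisopropylsilyl)oxy]phenol
Product: 5 [4-(methoxymethoxy)-2-methylphenoxy]triisopropylsilane
Conditions: MOMCl, i-Pr2NEt, CH2Cl2, 0 → 23 °C
Reagents that add atoms: chloromethyl methyl ether, COCCl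
Why: O-alkylation of the phenol with the chloromethyl ether gives a small, base-stable acetal that will sit next to the aryne.

Step 4
Reactants: 5 [4-(methoxymethoxy)-2-methylphenoxy]triisopropylsilane
Product: 6 [4-bromo-5-(methoxymethoxy)-2-methylphenoxy]triisopropylsilane
Conditions: NBS, MeCN, 0 °C
Reagents that add atoms: N-bromosuccinimide, O=C1CCC(=O)N1Br
Why: Electrophilic aromatic bromination should occur at the one position that is ortho to the acetal oxygen and para to the methyl group, the other activated positions being flanked by two substituents or by the bulky silyl ether.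

Step 5
Reactants: 7 2-bromofuran; 8 ethynyltrimethylsilane
Product: 9 (furan-2-ylethynyl)trimethylsilane
Conditions: PdCl2(PPh3)2 (2 mol %), CuI (4 mol %), i-Pr2NH, THF, 23 °C
Reagents that add atoms: none
Why: Sonogashira coupling of the 2-bromofuran with the terminal alkyne.

Step 6
Reactants: 6 [4-bromo-5-(methoxymethoxy)-2-methylphenoxy]triisopropylsilane; 9 (furan-2-ylethynyl)trimethylsilane
Product: 11 rac-{[8-(methoxymethoxy)-6-methyl-5-[(triisopropylsilyl)oxy]-1,4-dihydro-1,4-epoxynaphthalen-1-yl]ethynyl}trimethylsilane, via aryne 10 (not isolated)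
Conditions: lithium 2,2,6,6-tetramethylpiperidide (1.3 equiv) added to 6 and 9 (3 equiv), THF, −78 → 23 °C
Reagents that add atoms: none
Why: Deprotonation between Br and the silyl ether and loss of LiBr give aryne 10, which the furan traps in an aryne Diels–Alder reaction; the silyloxy group, pushed toward the aryne by the neighbouring methyl, should steer the alkynyl-bearing furan carbon to the aryne carbon next to the small MOM ether (the regioisomer is removed by chromatography), and the racemic bridgehead centres are of no consequence because they are erased in step 19.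

Step 7
Reactants: 11 rac-{[8-(methoxymethoxy)-6-methyl-5-[(triisopropylsilyl)oxy]-1,4-dihydro-1,4-epoxynaphthalen-1-yl]ethynyl}trimethylsilane
Product: 12 rac-1-ethynyl-8-(methoxymethoxy)-6-methyl-1,4-dihydro-1,4-epoxynaphthalen-5-ol
Conditions: TBAF (2.5 equiv), THF, 0 °C; aq. NH4Cl
Reagents that add atoms: none
Why: Fluoride cleaves both the aryl silyl ether and the C-silyl alkyne (Si–F bond formation) while the MOM ether and the oxygen bridge are inert.

Step 8
Reactants: 12 rac-1-ethynyl-8-(methoxymethoxy)-6-methyl-1,4-dihydro-1,4-epoxynaphthalen-5-ol; 13 4-bromo-2-methylbutan-2-ol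
Product: 14 rac-4-{[1-ethynyl-8-(methoxymethoxy)-6-methyl-1,4-dihydro-1,4-epoxynaphthalen-5-yl]oxy}-2-methylbutan-2-ol
Conditions: Cs2CO3, DMF, 50 °C
Reagents that add atoms: none
Why: Williamson etherification of the caesium phenoxide with the primary bromide; the tertiary hydroxyl and the terminal alkyne are not alkylated under carbonate conditions.

Step 9
Reactants: 14 rac-4-{[1-ethynyl-8-(methoxymethoxy)-6-methyl-1,4-dihydro-1,4-epoxynaphthalen-5-yl]oxy}-2-methylbutan-2-ol
Product: 17 rac-4-{[8-(methoxymethoxy)-6-methyl-1-{[(triisopropylsilyl)oxy]ethynyl}-1,4-dihydro-1,4-epoxynaphthalen-5-yl]oxy}-2-methylbutan-2-yl acetate, via dilithium ynolate alkoxide 15 (not isolated), via lithium alkoxide of the ynol silyl ether 16 (not isolated)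
Conditions: LiN(SiMe3)2 (2.2 equiv), THF, −78 °C; LiOOt-Bu (from t-BuOOH and LiN(SiMe3)2), −78 → 0 °C; i-Pr3SiOTf, −78 °C; Ac2O, −78 → 0 °C
Reagents that add atoms: lithium tert-butyl peroxide, [Li+].CC(C)(C)O[O-]; triisopropylsilyl trifluoromethanesulfonate, CC(C)[Si](OS(=O)(=O)C(F)(F)F)(C(C)C)C(C)C; acetic anhydride, CC(=O)OC(C)=O
Why: Oxidation of the lithium acetylide by the lithium peroxide gives the ynolate, the bulky silyl triflate silylates it on oxygen while the hindered tertiary alkoxide is left alone (as is the tert-butoxide by-product), and that alkoxide is then acetylated by Ac2O, so the acetate enters only after all strongly basic operations; the non-nucleophilic amide base avoids opening of the strained oxabicycle.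

Step 10
Reactants: 18 3,5-dihydroxybenzyl alcohol
Product: 19 1,3-bis(methoxymethoxy)-5-[(methoxymethoxy)methyl]benzene
Conditions: NaH, MOMCl, DMF, 0 → 23 °C
Reagents that add atoms: chloromethyl methyl ether, COCCl
Why: Exhaustive O-alkylation of the two phenoxides and the benzylic alkoxide with the chloromethyl ether.

Step 11
Reactants: 19 1,3-bis(methoxymethoxy)-5-[(methoxymethoxy)methyl]benzene
Product: 21 1-{2,6-bis(methoxymethoxy)-4-[(methoxymethoxy)methyl]phenyl}ethan-1-one, via aryllithium 20 (not isolated)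
Conditions: n-BuLi, THF, 0 °C; N-methoxy-N-methylacetamide, −78 → 0 °C
Reagents that add atoms: N-methoxy-N-methylacetamide, CON(C)C(C)=O
Why: Directed ortho-lithiation between the two MOM ethers and acylation of the aryllithium by the Weinreb amide, whose chelated adduct prevents over-addition.

Step 12
Reactants: 21 1-{2,6-bis(methoxymethoxy)-4-[(methoxymethoxy)methyl]phenyl}ethan-1-one
Product: 22 1-{2-hydroxy-6-(methoxymethoxy)-4-[(methoxymethoxy)methyl]phenyl}ethan-1-one
Conditions: HCl (0.5 M in MeOH), 0 → 23 °C, stopped after loss of one aryl MOM group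
Reagents that add atoms: none
Why: Acid-catalysed acetal exchange removes one aryl MOM group ortho to the ketone (carbonyl-assisted) and then slows because the new phenol is hydrogen-bonded to the ketone, the benzylic MOM ether being slower still.

Step 13
Reactants: 22 1-{2-hydroxy-6-(methoxymethoxy)-4-[(methoxymethoxy)methyl]phenyl}ethan-1-one
Product: 23 (E)-3-(dimethylamino)-1-{2-hydroxy-6-(methoxymethoxy)-4-[(methoxymethoxy)methyl]phenyl}prop-2-en-1-one
Conditions: Me2NCH(OMe)2, toluene, 90 °C
Reagents that add atoms: N,N-dimethylformamide dimethyl acetal, COC(OC)N(C)C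
Why: Condensation of the methyl ketone with the amide acetal gives the (E)-enaminone.

Step 14
Reactants: 23 (E)-3-(dimethylamino)-1-{2-hydroxy-6-(methoxymethoxy)-4-[(methoxymethoxy)methyl]phenyl}prop-2-en-1-one
Product: 24 methyl 2-{5-(methoxymethoxy)-7-[(methoxymethoxy)methyl]-4-oxo-4H-chromen-3-yl}-2-oxoacetate
Conditions: ClCOCO2Me, pyridine, CH2Cl2, 0 → 23 °C
Reagents that add atoms: methyl chlorooxoacetate, COC(=O)C(Cl)=O
Why: C-acylation of the enaminone at its nucleophilic α-carbon, then conjugate addition of the phenol and loss of dimethylamine, closes the pyranone (enaminone route to 3-acylchromones).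

Step 15
Reactants: 24 methyl 2-{5-(methoxymethoxy)-7-[(methoxymethoxy)methyl]-4-oxo-4H-chromen-3-yl}-2-oxoacetate
Product: 25 rac-methyl 2-hydroxy-2-{5-(methoxymethoxy)-7-[(methoxymethoxy)methyl]-4-oxo-4H-chromen-3-yl}but-3-enoate
Conditions: CH2=CHMgBr, CeCl3, THF, −78 °C
Reagents that add atoms: vinylmagnesium bromide, C=C[Mg]Br
Why: The organocerium reagent should add 1,2 to the ketone of the α-keto ester, the most electrophilic carbonyl group, and not in the conjugate sense to C-2 of the 3-acylchromone; C-a is formed racemic.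

Step 16
Reactants: 25 rac-methyl 2-hydroxy-2-{5-(methoxymethoxy)-7-[(methoxymethoxy)methyl]-4-oxo-4H-chromen-3-yl}but-3-enoate
Product: 27 rac-methyl 2-{2-ethenyl-5-(methoxymethoxy)-7-[(methoxymethoxy)methyl]-4-oxo-4H-chromen-3-yl}-2-hydroxybut-3-enoate, via C-2 zincated zinc alkoxide 26 (not isolated)
Conditions: TMPZnCl·LiCl (2.2 equiv), THF, 23 °C; then vinyl bromide, Pd(PPh3)4 (5 mol %), 50 °C
Reagents that add atoms: bromoethene, C=CBr
Why: The hindered zinc amide forms the zinc alkoxide and then removes the acidic C-2 hydrogen of the chromone (ester-tolerant directed zincation), and Negishi coupling with vinyl bromide installs the second vinyl group.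

Step 17
Reactants: 27 rac-methyl 2-{2-ethenyl-5-(methoxymethoxy)-7-[(methoxymethoxy)methyl]-4-oxo-4H-chromen-3-yl}-2-hydroxybut-3-enoate
Product: 28 rac-methyl 1-hydroxy-8-(methoxymethoxy)-6-[(methoxymethoxy)methyl]-9-oxo-1,9-dihydrocyclopenta[b]chromene-1-carboxylate
Conditions: second-generation Grubbs catalyst (5 mol %), CH2Cl2, 40 °C
Reagents that add atoms: none
Why: Ring-closing metathesis of the two vinyl groups forms the five-membered ring (C-b=C-c) with loss of ethene; C-a is quaternary, so the cyclopentadiene cannot shift hydrogen.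

Step 18
Reactants: 28 rac-methyl 1-hydroxy-8-(methoxymethoxy)-6-[(methoxymethoxy)methyl]-9-oxo-1,9-dihydrocyclopenta[b]chromene-1-carboxylate
Product: 29 methyl (1S)-1-hydroxy-8-(methoxymethoxy)-6-[(methoxymethoxy)methyl]-9-oxo-1,9-dihydrocyclopenta[b]chromene-1-carboxylate
Conditions: preparative SFC on an amylose tris(3,5-dimethylphenylcarbamate) phase, CO2/MeOH
Reagents that add atoms: none
Why: Chromatographic resolution on a chiral stationary phase delivers the (1S) enantiomer, whose single stereocentre C-a controls all others in step 19.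

Step 19
Reactants: 17 rac-4-{[8-(methoxymethoxy)-6-methyl-1-{[(triisopropylsilyl)oxy]ethynyl}-1,4-dihydro-1,4-epoxynaphthalen-5-yl]oxy}-2-methylbutan-2-yl acetate; 29 methyl (1S)-1-hydroxy-8-(methoxymethoxy)-6-[(methoxymethoxy)methyl]-9-oxo-1,9-dihydrocyclopenta[b]chromene-1-carboxylate
Product: 31 bridgehead ynol silyl ether of the full skeleton (cis-exo-fused cyclopenta[b]chromone on the oxabenzonorbornene; C≡C–OSi(i-Pr)3 on C-e; three MOM ethers; side-chain acetate; C-a S; C-b R; C-c R; C-d R; C-e R), via isobenzofuran 30 (not isolated)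
Conditions: 17 (1.3 equiv) added slowly to 29 and 3,6-di(pyridin-2-yl)-1,2,4,5-tetrazine (1.35 equiv), CH2Cl2, 0 → 23 °C; then 40 °C
Reagents that add atoms: none
Why: The tetrazine adds to the strained alkene of 17 (inverse-demand Diels–Alder), loses N2 and fragments by retro-Diels–Alder to the achiral isobenzofuran 30, which adds to the C-b=C-c bond of 29 in a normal Diels–Alder reaction; the unsubstituted diene terminus C-d should bond to C-c (the electrophilic δ-carbon next to quaternary C-a) and C-e to C-b, on the face of 29 that carries the small hydroxyl and in the exo mode, where that hydroxyl can hydrogen-bond to the furan oxygen and the C-a substituents avoid ring F, so C-b, C-c, C-d and C-e are set relative to C-a.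

Step 20
Reactants: 32 3-bromocyclobutan-1-one
Product: 33 cyclobut-2-en-1-one
Conditions: n-Bu3N, 23 °C, product taken off in vacuo into a cold trap and used at once as a toluene solution
Reagents that add atoms: none
Why: Dehydrobromination of the β-bromo ketone by the tertiary amine (E1cB elimination) gives the strained enone, which is removed as it forms.

Step 21
Reactants: 31 bridgehead ynol silyl ether of the full skeleton; 33 cyclobut-2-en-1-one
Product: 38 mono-silyl tris-MOM aspergichromone B (2-hydroxy-6-[(triisopropylsilyl)oxy]phenyl on C-e; C-a S; C-b R; C-c R; C-d R; C-e S), via vinylketene 34 (not isolated), via vinylcyclobutenone adduct 35 (not isolated), via dienylketene 36 (not isolated), via cyclohexadienone tautomer 37 (not isolated)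
Conditions: 33 (3 equiv, in portions), toluene, 80 °C, sealed tube; then 110 °C
Reagents that add atoms: none
Why: Cyclobutenone opens (4π) to vinylketene 34; the ynol ether adds to the ketene C=C in a [2+2] sense with its C-e-bound carbon C-1′ bonding to the ketene carbonyl carbon C-2′ and its oxygen-bearing carbon C-6′ bonding to C-5′ (35); 4π opening of the C-2′–C-5′ bond gives dienylketene 36, and 6π closure (C-2′–C-3′) followed by tautomerisation of 37 gives the phenol. The closest known reaction is the Danheiser benzannulation of cyclobutenone-derived vinylketenes with trialkylsilyloxyalkynes to resorcinol monosilyl ethers. The four-membered ring closes by ketene–alkyne [2+2] cycloaddition and the six-membered ring by 6π electrocyclisation of the dienylketene. No stereocentre is formed and the five existing ones are untouched because every event is neutral and pericyclic. The step needs C-1′ to end between C–OH and C–OSi, which the polarisation of the ynol ether (nucleophilic at the carbon remote from oxygen) secures, and it needs the ketene to choose the ynol ether over the tertiary C-a hydroxyl, which the hindered, hydrogen-bonded position of that hydroxyl and portionwise addition of 33 should secure. A bridgehead alkyne is far slimmer than the finished 2,6-dioxygenated aryl group, which is why C-e could be carried through the cycloaddition of step 19 without strain.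

Step 22
Reactants: 38 mono-silyl tris-MOM aspergichromone B
Product: 39 tris-MOM aspergichromone B (2,6-dihydroxyphenyl on C-e; MOM ethers on the ring F phenol, the chromone 5-oxygen and the benzylic oxygen)
Conditions: TBAF, AcOH (1:1), THF, 0 → 23 °C
Reagents that add atoms: none
Why: Buffered fluoride cleaves the aryl silyl ether (a silyl group that has migrated to the neighbouring phenol oxygen gives the same symmetric resorcinol) without hydrolysing the tertiary acetate or the methyl ester.

Step 23
Reactants: 39 tris-MOM aspergichromone B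
Product: 40 aspergichromone B
Conditions: ZnBr2, n-PrSH, CH2Cl2, 0 °C
Reagents that add atoms: none
Why: Lewis acid-assisted thiolysis of the three MOM acetals (acetal exchange to the thioacetal) under aprotic conditions should leave intact the tertiary acetate, the tertiary α-hydroxy ester and the oxygen bridge, whose bridgehead carbons cannot ionise.

**Compound list**

1 | 4-hydroxy-3-methylbenzaldehyde | Cc1cc(C=O)ccc1O | starting material
2 | 3-methyl-4-[(triisopropylsilyl)oxy]benzaldehyde | Cc1cc(C=O)ccc1O[Si](C(C)C)(C(C)C)C(C)C | intermediate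
3 | 3-methyl-4-[(triisopropylsilyl)oxy]phenyl formate | Cc1cc(OC=O)ccc1O[Si](C(C)C)(C(C)C)C(C)C | intermediate
4 | 3-methyl-4-[(triisopropylsilyl)oxy]phenol | Cc1cc(O)ccc1O[Si](C(C)C)(C(C)C)C(C)C | intermediate
5 | [4-(methoxymethoxy)-2-methylphenoxy]triisopropylsilane | Cc1cc(OCOC)ccc1O[Si](C(C)C)(C(C)C)C(C)C | intermediate
6 | [4-bromo-5-(methoxymethoxy)-2-methylphenoxy]triisopropylsilane | Cc1cc(OCOC)c(Br)cc1O[Si](C(C)C)(C(C)C)C(C)C | intermediate
7 | 2-bromofuran | Brc1ccco1 | starting material
8 | ethynyltrimethylsilane | C#C[Si](C)(C)C | starting material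
9 | (furan-2-ylethynyl)trimethylsilane | C[Si](C)(C)C#Cc1ccco1 | intermediate
10 | 6-(methoxymethoxy)-4-methyl-3-[(triisopropylsilyl)oxy]benzyne | CC1=C(O[Si](C(C)C)(C(C)C)C(C)C)C#CC(OCOC)=C1 | intermediate
11 | rac-{[8-(methoxymethoxy)-6-methyl-5-[(triisopropylsilyl)oxy]-1,4-dihydro-1,4-epoxynaphthalen-1-yl]ethynyl}trimethylsilane | C[Si](C)(C)C#CC12OC(C=C1)c1c(O[Si](C(C)C)(C(C)C)C(C)C)c(C)cc(OCOC)c12 | intermediate
12 | rac-1-ethynyl-8-(methoxymethoxy)-6-methyl-1,4-dihydro-1,4-epoxynaphthalen-5-ol | C#CC12OC(C=C1)c1c(O)c(C)cc(OCOC)c12 | intermediate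
13 | 4-bromo-2-methylbutan-2-ol | CC(C)(O)CCBr | starting material
14 | rac-4-{[1-ethynyl-8-(methoxymethoxy)-6-methyl-1,4-dihydro-1,4-epoxynaphthalen-5-yl]oxy}-2-methylbutan-2-ol | C#CC12OC(C=C1)c1c(OCCC(C)(C)O)c(C)cc(OCOC)c12 | intermediate
15 | dilithium ynolate alkoxide derived from 14 | [Li+].[Li+].[O-]C#CC12OC(C=C1)c1c(OCCC(C)(C)[O-])c(C)cc(OCOC)c12 | intermediate
16 | lithium alkoxide of the ynol triisopropylsilyl ether | [Li+].CC(C)[Si](OC#CC12OC(C=C1)c1c(OCCC(C)(C)[O-])c(C)cc(OCOC)c12)(C(C)C)C(C)C | intermediate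
17 | rac-4-{[8-(methoxymethoxy)-6-methyl-1-{[(triisopropylsilyl)oxy]ethynyl}-1,4-dihydro-1,4-epoxynaphthalen-5-yl]oxy}-2-methylbutan-2-yl acetate | CC(C)[Si](OC#CC12OC(C=C1)c1c(OCCC(C)(C)OC(C)=O)c(C)cc(OCOC)c12)(C(C)C)C(C)C | intermediate
18 | 3,5-dihydroxybenzyl alcohol | OCc1cc(O)cc(O)c1 | starting material
19 | 1,3-bis(methoxymethoxy)-5-[(methoxymethoxy)methyl]benzene | COCOCc1cc(OCOC)cc(OCOC)c1 | intermediate
20 | {2,6-bis(methoxymethoxy)-4-[(methoxymethoxy)methyl]phenyl}lithium | [Li]c1c(OCOC)cc(COCOC)cc1OCOC | intermediate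
21 | 1-{2,6-bis(methoxymethoxy)-4-[(methoxymethoxy)methyl]phenyl}ethan-1-one | CC(=O)c1c(OCOC)cc(COCOC)cc1OCOC | intermediate
22 | 1-{2-hydroxy-6-(methoxymethoxy)-4-[(methoxymethoxy)methyl]phenyl}ethan-1-one | CC(=O)c1c(O)cc(COCOC)cc1OCOC | intermediate
23 | (E)-3-(dimethylamino)-1-{2-hydroxy-6-(methoxymethoxy)-4-[(methoxymethoxy)methyl]phenyl}prop-2-en-1-one | CN(C)/C=C/C(=O)c1c(O)cc(COCOC)cc1OCOC | intermediate
24 | methyl 2-{5-(methoxymethoxy)-7-[(methoxymethoxy)methyl]-4-oxo-4H-chromen-3-yl}-2-oxoacetate | COC(=O)C(=O)c1coc2cc(COCOC)cc(OCOC)c2c1=O | intermediate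
25 | rac-methyl 2-hydroxy-2-{5-(methoxymethoxy)-7-[(methoxymethoxy)methyl]-4-oxo-4H-chromen-3-yl}but-3-enoate | COC(=O)C(O)(C=C)c1coc2cc(COCOC)cc(OCOC)c2c1=O | intermediate
26 | C-2 zincated zinc alkoxide of 25 | COC(=O)C(O[Zn]Cl)(C=C)c1c([Zn]Cl)oc2cc(COCOC)cc(OCOC)c2c1=O | intermediate
27 | rac-methyl 2-{2-ethenyl-5-(methoxymethoxy)-7-[(methoxymethoxy)methyl]-4-oxo-4H-chromen-3-yl}-2-hydroxybut-3-enoate | COC(=O)C(O)(C=C)c1c(C=C)oc2cc(COCOC)cc(OCOC)c2c1=O | intermediate
28 | rac-methyl 1-hydroxy-8-(methoxymethoxy)-6-[(methoxymethoxy)methyl]-9-oxo-1,9-dihydrocyclopenta[b]chromene-1-carboxylate | COC(=O)C1(O)c2c(oc3cc(COCOC)cc(OCOC)c3c2=O)C=C1 | intermediate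
29 | methyl (1S)-1-hydroxy-8-(methoxymethoxy)-6-[(methoxymethoxy)methyl]-9-oxo-1,9-dihydrocyclopenta[b]chromene-1-carboxylate | COC(=O)[C@@]1(O)c2c(oc3cc(COCOC)cc(OCOC)c3c2=O)C=C1 | intermediate
30 | 4-{[7-(methoxymethoxy)-5-methyl-1-{[(triisopropylsilyl)oxy]ethynyl}-2-benzofuran-4-yl]oxy}-2-methylbutan-2-yl acetate (isobenzofuran) | CC(=O)OC(C)(C)CCOc1c(C)cc(OCOC)c2c(C#CO[Si](C(C)C)(C(C)C)C(C)C)occ12 | intermediate
31 | bridgehead ynol silyl ether of the full skeleton, tris-MOM, side-chain acetate (C-a S, C-b R, C-c R, C-d R, C-e R; exo ring fusion, C-a OH syn to the oxygen bridge) | COC(=O)[C@@]1(O)c2c(oc3cc(COCOC)cc(OCOC)c3c2=O)[C@H]2[C@@H]1[C@H]1O[C@]2(C#CO[Si](C(C)C)(C(C)C)C(C)C)c2c(OCOC)cc(C)c(OCCC(C)(C)OC(C)=O)c21 | intermediate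
32 | 3-bromocyclobutan-1-one | O=C1CC(Br)C1 | starting material
33 | cyclobut-2-en-1-one | O=C1C=CC1 | intermediate
34 | vinylketene (buta-1,3-dien-1-one) | C=CC=C=O | intermediate
35 | 2-(C-e)-3-[(triisopropylsilyl)oxy]-4-vinylcyclobut-2-en-1-one adduct of 31 | COC(=O)[C@@]1(O)c2c(oc3cc(COCOC)cc(OCOC)c3c2=O)[C@H]2[C@@H]1[C@H]1O[C@]2(C4=C(O[Si](C(C)C)(C(C)C)C(C)C)C(C=C)C4=O)c2c(OCOC)cc(C)c(OCCC(C)(C)OC(C)=O)c21 | intermediate
36 | dienylketene from ring opening of 35 | COC(=O)[C@@]1(O)c2c(oc3cc(COCOC)cc(OCOC)c3c2=O)[C@H]2[C@@H]1[C@H]1O[C@]2(C(=C=O)C(O[Si](C(C)C)(C(C)C)C(C)C)=CC=C)c2c(OCOC)cc(C)c(OCCC(C)(C)OC(C)=O)c21 | intermediate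
37 | cyclohexa-2,4-dien-1-one tautomer of 38 | COC(=O)[C@@]1(O)c2c(oc3cc(COCOC)cc(OCOC)c3c2=O)[C@H]2[C@@H]1[C@H]1O[C@]2(C4=C(O[Si](C(C)C)(C(C)C)C(C)C)C=CCC4=O)c2c(OCOC)cc(C)c(OCCC(C)(C)OC(C)=O)c21 | intermediate
38 | mono-silyl tris-MOM aspergichromone B (C-a S, C-b R, C-c R, C-d R, C-e S) | COC(=O)[C@@]1(O)c2c(oc3cc(COCOC)cc(OCOC)c3c2=O)[C@H]2[C@@H]1[C@H]1O[C@]2(c2c(O)cccc2O[Si](C(C)C)(C(C)C)C(C)C)c2c(OCOC)cc(C)c(OCCC(C)(C)OC(C)=O)c21 | intermediate
39 | tris-MOM aspergichromone B | COC(=O)[C@@]1(O)c2c(oc3cc(COCOC)cc(OCOC)c3c2=O)[C@H]2[C@@H]1[C@H]1O[C@]2(c2c(O)cccc2O)c2c(OCOC)cc(C)c(OCCC(C)(C)OC(C)=O)c21 | intermediate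
40 | aspergichromone B (C-a S, C-b R, C-c R, C-d R, C-e S) | COC(=O)[C@@]1(O)c2c(oc3cc(CO)cc(O)c3c2=O)[C@H]2[C@@H]1[C@H]1O[C@]2(c2c(O)cccc2O)c2c(O)cc(C)c(OCCC(C)(C)OC(C)=O)c21 | target

**Step count**

Total steps: 23. Longest linear sequence: 13 steps (steps 10–18, then 19, 21, 22, 23, from 3,5-dihydroxybenzyl alcohol).

**Steps most likely to fail**

1. Step 21 (key step). What may go wrong: the [2+2] addition at the hindered bridgehead ynol ether is slow, so vinylketene is lost to dimerisation and to O-acylation of the hydroxyl groups, or the ynol ether loses its silyl group on prolonged heating. Fallback, setting out from 6, 7, 13 and 29 and coming back at 40: the aryl ring is carried in from the start. 1,3-Bis(methoxymethoxy)benzene is lithiated between its two acetal groups (n-BuLi) and transmetalated with ZnCl2 to [2,6-bis(methoxymethoxy)phenyl]zinc chloride F1, which is coupled with 7 (Pd(PPh3)4) to 2-[2,6-bis(methoxymethoxy)phenyl]furan F2. F2 replaces 9 in the aryne Diels–Alder reaction with 6 (conditions of step 6) to give the 1-aryl oxabenzonorbornadiene F3. TBAF frees phenol F4, alkylation with 13 (Cs2CO3, DMF) gives tertiary alcohol F5, and Ac2O with 4-(dimethylamino)pyridine gives acetate F6, ordinary acylation being safe in the absence of an ynol ether. Tetrazine treatment of F6 in the presence of 29 (conditions of step 19) releases the arylisobenzofuran F7 and gives the pentakis-MOM adduct F8, which ZnBr2/n-PrSH converts into 40.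

2. Step 19. What may go wrong: the tetrazine is consumed by the electron-rich ynol ether, the ynol-substituted isobenzofuran is trapped by unreacted strained alkene or oligomerises before it meets the hindered dienophile, or approach drifts to the endo mode or the ester face. Fallback, setting out from 17 and 33 and coming back at 38: the order of the two cycloadditions is inverted. 17 is benzannulated with 33 first (conditions of step 21) to the aryl-substituted oxabenzonorbornadiene F9. The tetrazine then releases from F9 the arylisobenzofuran F10, which carries no tetrazine-sensitive group and can be heated with 29 (toluene, 80–100 °C) so that the cycloaddition can equilibrate toward the exo adduct, giving 38 directly.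

3. Step 16. What may go wrong: zincation at C-2 is incomplete or unselective in the presence of the zinc alkoxide, or the free allylic alkoxide diverts the palladium-catalysed coupling. Fallback, setting out from 22 and coming back at 28, with neither C-2 metalation nor metathesis: 22 is condensed with N,N-dimethylacetamide dimethyl acetal to the β-methyl enaminone F11, which methyl chlorooxoacetate and pyridine convert into the 2-methyl-3-methoxalylchromone F12. Vinylcerium addition (as in step 15) gives the vinyl carbinol F13, and ozonolysis (O3, CH2Cl2/MeOH, −78 °C; Me2S) gives the α-hydroxy aldehyde F14. A vinylogous aldol condensation of the acidic 2-methyl group onto the aldehyde (DBU, CH2Cl2) closes the five-membered ring and dehydrates to 28.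

**Further compounds**

F1 | step 21 | [2,6-bis(methoxymethoxy)phenyl]zinc chloride | COCOc1cccc(OCOC)c1[Zn]Cl
F2 | step 21 | 2-[2,6-bis(methoxymethoxy)phenyl]furan | COCOc1cccc(OCOC)c1-c1ccco1
F3 | step 21 | rac-{[1-[2,6-bis(methoxymethoxy)phenyl]-8-(methoxymethoxy)-6-methyl-1,4-dihydro-1,4-epoxynaphthalen-5-yl]oxy}triisopropylsilane | COCOc1cccc(OCOC)c1C12OC(C=C1)c1c(O[Si](C(C)C)(C(C)C)C(C)C)c(C)cc(OCOC)c12
F4 | step 21 | rac-1-[2,6-bis(methoxymethoxy)phenyl]-8-(methoxymethoxy)-6-methyl-1,4-dihydro-1,4-epoxynaphthalen-5-ol | COCOc1cccc(OCOC)c1C12OC(C=C1)c1c(O)c(C)cc(OCOC)c12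
F5 | step 21 | rac-4-{[1-[2,6-bis(methoxymethoxy)phenyl]-8-(methoxymethoxy)-6-methyl-1,4-dihydro-1,4-epoxynaphthalen-5-yl]oxy}-2-methylbutan-2-ol | COCOc1cccc(OCOC)c1C12OC(C=C1)c1c(OCCC(C)(C)O)c(C)cc(OCOC)c12
F6 | step 21 | rac-4-{[1-[2,6-bis(methoxymethoxy)phenyl]-8-(methoxymethoxy)-6-methyl-1,4-dihydro-1,4-epoxynaphthalen-5-yl]oxy}-2-methylbutan-2-yl acetate | COCOc1cccc(OCOC)c1C12OC(C=C1)c1c(OCCC(C)(C)OC(C)=O)c(C)cc(OCOC)c12
F7 | step 21 | 4-{[1-[2,6-bis(methoxymethoxy)phenyl]-7-(methoxymethoxy)-5-methyl-2-benzofuran-4-yl]oxy}-2-methylbutan-2-yl acetate | CC(=O)OC(C)(C)CCOc1c(C)cc(OCOC)c2c(-c3c(OCOC)cccc3OCOC)occ12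
F8 | step 21 | pentakis-MOM aspergichromone B | COC(=O)[C@@]1(O)c2c(oc3cc(COCOC)cc(OCOC)c3c2=O)[C@H]2[C@@H]1[C@H]1O[C@]2(c2c(OCOC)cccc2OCOC)c2c(OCOC)cc(C)c(OCCC(C)(C)OC(C)=O)c21
F9 | step 19 | rac-4-{[1-{2-hydroxy-6-[(triisopropylsilyl)oxy]phenyl}-8-(methoxymethoxy)-6-methyl-1,4-dihydro-1,4-epoxynaphthalen-5-yl]oxy}-2-methylbutan-2-yl acetate | CC(=O)OC(C)(C)CCOc1c(C)cc(OCOC)c2c1C1C=CC2(c2c(O)cccc2O[Si](C(C)C)(C(C)C)C(C)C)O1
F10 | step 19 | 4-{[1-{2-hydroxy-6-[(triisopropylsilyl)oxy]phenyl}-7-(methoxymethoxy)-5-methyl-2-benzofuran-4-yl]oxy}-2-methylbutan-2-yl acetate | CC(=O)OC(C)(C)CCOc1c(C)cc(OCOC)c2c(-c3c(O)cccc3O[Si](C(C)C)(C(C)C)C(C)C)occ12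
F11 | step 16 | (E)-3-(dimethylamino)-1-{2-hydroxy-6-(methoxymethoxy)-4-[(methoxymethoxy)methyl]phenyl}but-2-en-1-one | CN(C)/C(C)=C/C(=O)c1c(O)cc(COCOC)cc1OCOC
F12 | step 16 | methyl 2-{5-(methoxymethoxy)-7-[(methoxymethoxy)methyl]-2-methyl-4-oxo-4H-chromen-3-yl}-2-oxoacetate | COC(=O)C(=O)c1c(C)oc2cc(COCOC)cc(OCOC)c2c1=O
F13 | step 16 | rac-methyl 2-hydroxy-2-{5-(methoxymethoxy)-7-[(methoxymethoxy)methyl]-2-methyl-4-oxo-4H-chromen-3-yl}but-3-enoate | COC(=O)C(O)(C=C)c1c(C)oc2cc(COCOC)cc(OCOC)c2c1=O
F14 | step 16 | rac-methyl 2-hydroxy-2-{5-(methoxymethoxy)-7-[(methoxymethoxy)methyl]-2-methyl-4-oxo-4H-chromen-3-yl}-3-oxopropanoate | COC(=O)C(O)(C=O)c1c(C)oc2cc(COCOC)cc(OCOC)c2c1=O
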